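**Plan**

1. Numbering used throughout: ring A is C1(OH)–C2–C3(Cl)–C4(Me, side chain)–C5–C10(Me); ring B is C5–C6–C7=C8(C12 ester)–C9(C11 formyl)–C10; β is the face of the C10 methyl.
2. Feature: a chlorine sitting equatorially on C3, next to quaternary C4 of the trans-fused rings A and B, is the mark left by a head-to-tail cyclization begun at a C3/C4 chloronium ion; the C8/C11 oxygenation maps onto a β-keto ester terminator.
3. Retrosynthesis: cut the side-chain alkene (cross-metathesis) and C8–C12 (carbonylation), then C4–C5 and C9–C10 together, then C8–C9 (diazo ester homologation), the allyl C–C bond (epoxide/vinyl cuprate), C3=C4 and C5=C10 (two methacrolein cross-metatheses) and C1–C2 (allylboration).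
4. Forward: the chain is grown from the C8 end (C8 → C5=C10 → C1 → C2/C3=C4 → allyl → C9/C11), rings A and B close in one operation, and C12, the side chain and the aldehyde come last.
5. Stereochemistry: C1 from reagent-controlled allylboration; C3 and C4 from asymmetric epoxidation and invertive chloride opening at C3; C5, C9 and C10 from chair–chair anti addition across the (E)-C5=C10 alkene, relayed from C3/C4 through the chloronium ion; side-chain (E) geometry from metathesis.

Key step: step 15

Remark: methyl diazoacetate and the B-allyldiisopinocampheylborane of the (+)-α-pinene series are taken as purchasable reagents; the ester alkyl of the β-keto ester is a spectator, because C11 is reduced after the cyclization.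

**Route**

Step 1
Reactants: 1 pent-4-en-1-ol
Product: 2 tert-butyldimethyl(pent-4-en-1-yloxy)silane
Conditions: TBSCl, imidazole, CH2Cl2, 0 °C → rt
Reagents that add atoms: tert-butyldimethylsilyl chloride, CC(C)(C)[Si](C)(C)Cl
Why: Imidazole-promoted silylation of a primary alcohol is routine and masks the future C8 oxygen until the β-keto ester is needed.

Step 2
Reactants: 2 silyl ether; 3 methacrolein
Product: 4 (2E)-6-[(tert-butyldimethylsilyl)oxy]-2-methylhex-2-enal
Conditions: 3 (excess), second-generation Grubbs catalyst (H2IMes)(PCy3)Cl2Ru=CHPh (5 mol%), CH2Cl2, 40 °C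
Reagents that add atoms: none
Why: Olefin cross-metathesis of a terminal alkene with methacrolein is known to give 2-methyl-2-enals with high (E) selectivity, which fixes the (E)-C5=C10 geometry that later becomes the trans ring fusion.

Step 3
Reactants: 4 enal
Product: 5 (4S,5E)-9-[(tert-butyldimethylsilyl)oxy]-5-methylnona-1,5-dien-4-ol
Conditions: B-allyldiisopinocampheylborane [(+)-α-pinene series, (1R,2S,3R,5R)-isopinocampheyl groups], Et2O, −78 °C; then NaOH, H2O2
Reagents that add atoms: B-allyldiisopinocampheylborane, C=CCB([C@@H]1C[C@@H]2C[C@H]([C@H]1C)C2(C)C)[C@@H]1C[C@@H]2C[C@H]([C@H]1C)C2(C)C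
Why: Brown asymmetric allylboration: the (+)-α-pinene-derived reagent transfers allyl to the Si face of the α-branched enal through a chair six-membered transition state and sets C1 as (S) under reagent control.

Step 4
Reactants: 5 homoallylic alcohol
Product: 6 (4S,5E)-4,9-bis[(tert-butyldimethylsilyl)oxy]-5-methylnona-1,5-diene
Conditions: TBSCl, imidazole, DMF, rt
Reagents that add atoms: tert-butyldimethylsilyl chloride, CC(C)(C)[Si](C)(C)Cl
Why: Silylation of the allylic C1 alcohol gives an ether that, unlike an allylic ester, is inert to the hydride, titanium and cuprate steps that follow.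

Step 5
Reactants: 6 bis-silyl diene; 3 methacrolein
Product: 7 (2E,5S,6E)-5,10-bis[(tert-butyldimethylsilyl)oxy]-2,6-dimethyldeca-2,6-dienal
Conditions: 3 (excess), second-generation Grubbs catalyst (5 mol%), CH2Cl2, 40 °C
Reagents that add atoms: none
Why: A second cross-metathesis with methacrolein engages only the monosubstituted alkene (the trisubstituted C5=C10 alkene is unreactive) and delivers the (E)-C3=C4 enal needed for a trans-epoxide.

Step 6
Reactants: 7 dienal
Product: 8 (2E,5S,6E)-5,10-bis[(tert-butyldimethylsilyl)oxy]-2,6-dimethyldeca-2,6-dien-1-ol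
Conditions: NaBH4, CeCl3·7H2O, MeOH, 0 °C
Reagents that add atoms: none
Why: Luche reduction gives clean 1,2-reduction of the enal to the (E)-allylic alcohol required for a directed epoxidation.

Step 7
Reactants: 8 allylic alcohol
Product: 9 {(2R,3R)-3-[(2S,3E)-2,7-bis[(tert-butyldimethylsilyl)oxy]-3-methylhept-3-en-1-yl]-2-methyloxiran-2-yl}methanol
Conditions: Ti(OiPr)4 (10 mol%), D-(−)-diethyl tartrate (12 mol%), t-BuOOH, 4 Å molecular sieves, CH2Cl2, −20 °C
Reagents that add atoms: tert-butyl hydroperoxide, CC(C)(C)OO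
Why: Katsuki–Sharpless asymmetric epoxidation of an (E)-2-methylallylic alcohol with D-(−)-tartrate delivers oxygen to one face under reagent control and sets C3 and C4 (both R at this stage), while the silylated C1 carbinol and its alkene take no part.

Step 8
Reactants: 9 epoxy alcohol
Product: 10 (2R,3S,5S,6E)-5,10-bis[(tert-butyldimethylsilyl)oxy]-3-chloro-2,6-dimethyldec-6-ene-1,2-diol
Conditions: Ti(OiPr)4, Et2NH·HCl, CH2Cl2, rt
Reagents that add atoms: diethylamine hydrochloride, CCNCC.Cl
Why: Titanium-assisted opening of a 2,3-epoxy alcohol by chloride occurs at the carbon remote from the chelating hydroxymethyl group, here the less substituted C3, by SN2 with inversion, so C3 becomes (S) and the C4 oxygen stays as the tertiary alcohol.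

Step 9
Reactants: 10 chloro diol
Product: 12 (2R)-2-[(1S,3S,4E)-3,8-bis[(tert-butyldimethylsilyl)oxy]-1-chloro-4-methyloct-4-en-1-yl]-2-methyloxirane, via primary tosylate 11 (not isolated)
Conditions: TsCl, Et3N, Bu2SnO (cat.), CH2Cl2, 0 °C; then K2CO3, MeOH, 0 °C
Reagents that add atoms: none
Why: Tin-catalysed monotosylation of the primary hydroxyl of the 1,2-diol followed by base closes the 2,2-disubstituted epoxide by intramolecular Williamson displacement at the primary carbon, far faster than attack on the secondary chloride, and C4 keeps its configuration because its C–O bond is not broken.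

Step 10
Reactants: 12 terminal epoxide
Product: 13 (4R,5S,7S,8E)-7,12-bis[(tert-butyldimethylsilyl)oxy]-5-chloro-4,8-dimethyldodeca-1,8-dien-4-ol
Conditions: CH2=CHMgBr, CuI (10 mol%), THF, −40 °C; NH4Cl quench at −40 °C
Reagents that add atoms: vinylmagnesium bromide, C=C[Mg]Br
Why: Copper-catalysed Grignard opening of a 2,2-disubstituted epoxide takes place at the CH2 terminus and turns the former hydroxymethyl carbon into the allyl group without touching C3 or C4, a cold quench keeping the magnesium alkoxide from displacing the neighbouring chloride.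

Step 11
Reactants: 13 bis-silyl chlorohydrin
Product: 14 (4E,6S,8S,9R)-8-chloro-5,9-dimethyldodeca-4,11-diene-1,6,9-triol
Conditions: HF·pyridine, pyridine, THF, 0 °C → rt
Reagents that add atoms: none
Why: Buffered HF·pyridine removes both silyl ethers under mildly acidic conditions that cannot close the chlorohydrin to an epoxide.

Step 12
Reactants: 14 triol
Product: 15 (4E,6S,8S,9R)-8-chloro-6,9-dihydroxy-5,9-dimethyldodeca-4,11-dienal
Conditions: TEMPO (10 mol%), PhI(OAc)2, CH2Cl2, rt
Reagents that add atoms: none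
Why: TEMPO/PhI(OAc)2 oxidation is selective for primary over secondary alcohols on steric grounds and stops at the aldehyde, so only the C8 hydroxyl is oxidised.

Step 13
Reactants: 15 hydroxy aldehyde
Product: 16 (4E,6S,8S,9R)-8-chloro-9-hydroxy-5,9-dimethyl-1-oxododeca-4,11-dien-6-yl acetate
Conditions: Ac2O, pyridine, DMAP (cat.), CH2Cl2, 0 °C
Reagents that add atoms: acetic anhydride, CC(=O)OC(C)=O
Why: DMAP-catalysed acetylation acylates the secondary C1 alcohol and leaves the tertiary C4 alcohol untouched, installing the electron-poor ester wanted on O1.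

Step 14
Reactants: 16 acetoxy aldehyde
Product: 17 methyl (6E,8S,10S,11R)-8-(acetyloxy)-10-chloro-11-hydroxy-7,11-dimethyl-3-oxotetradeca-6,13-dienoate
Conditions: N2CHCO2Me, SnCl2 (10 mol%), CH2Cl2, rt
Reagents that add atoms: methyl diazoacetate, COC(=O)C=[N+]=[N-]
Why: Roskamp homologation: SnCl2-catalysed addition of the diazo ester to the aldehyde and 1,2-hydride shift with loss of N2 gives the β-keto ester under conditions mild enough for the acetate and the chlorohydrin.

Step 15
Reactants: 17 acyclic chlorohydrin β-keto ester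
Product: 19 methyl (1R,4aR,5S,6S,8S,8aS)-8-(acetyloxy)-6-chloro-5,8a-dimethyl-2-oxo-5-(prop-2-en-1-yl)decahydronaphthalene-1-carboxylate, via chloronium ion 18 (not isolated)
Conditions: SnCl4 (3 equiv), CH2Cl2, −78 → −20 °C
Reagents that add atoms: none
Why: Proposed new method: SnCl4 complexes the C4 tertiary hydroxyl, the anti-periplanar C3 chlorine expels it to give a C3/C4 chloronium ion of one configuration, the C5=C10 alkene opens this ion at C4 on the side opposite chlorine, and the C10 cation is taken at C9 by the tin-bound enol of the β-keto ester. The closest known reaction types are the racemic chloronium-induced polyene cyclization with Et2SCl·SbCl6 and the enantiospecific bromonium polyene cyclization that starts from enantiopure bromohydrin derivatives. Ring A closes 6-endo at the chloronium carbon and ring B closes 6-endo at the C10 cation, each through a chair. C4 keeps its configuration by double inversion (chlorine in, then C5 in); C5 and C10 are set by anti addition across the (E)-alkene in the chair–chair array (trans fusion, C10 methyl axial); C9 settles with the ester equatorial because this position is epimerisable in a β-keto ester. The step needs chlorine participation to outrun both direct attack of the alkene on C4 and an open C4 cation, and it needs the fold with O1 axial: the anti chlorohydrin configuration fixes the chloronium face, an equatorial O1 would clash with the C9 ester across the peri positions, and the acetate oxygen is too weakly nucleophilic to close a tetrahydrofuran onto C4.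

Step 16
Reactants: 19 decalin β-keto ester
Product: 20 C8 ethylene ketal of 19 (1,3-dioxolane at C8; all stereocentres as in 19)
Conditions: Me3SiOCH2CH2OSiMe3, Me3SiOTf (cat.), CH2Cl2, −78 → −20 °C
Reagents that add atoms: 1,2-bis(trimethylsilyloxy)ethane, C[Si](C)(C)OCCO[Si](C)(C)C
Why: Noyori ketalisation protects the C8 ketone of the β-keto ester without epimerising C9, so that the ester can be reduced alone.

Step 17
Reactants: 20 ketal ester
Product: 22 keto diol (C8 ketone, 9β-hydroxymethyl, 1α-hydroxy, 3β-chloro, 4β-methyl, 4α-allyl, 5α-H, 10β-methyl), via diol ketal 21 (not isolated)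
Conditions: LiAlH4, THF, 0 °C; then 1 M HCl, THF, rt
Reagents that add atoms: water, O
Why: LiAlH4 reduces the C11 ester to the primary alcohol and cleaves the acetate while the neopentyl-type secondary chloride and the ketal are inert, and the acidic work-up then hydrolyses the dioxolane to return the C8 ketone with C9 still carrying its equatorial substituent.

Step 18
Reactants: 22 keto diol
Product: 23 bis(triethylsilyl) ether of 22 (O1 and O11 silylated)
Conditions: Et3SiOTf, 2,6-lutidine, CH2Cl2, −78 °C
Reagents that add atoms: triethylsilyl trifluoromethanesulfonate, CC[Si](CC)(CC)OS(=O)(=O)C(F)(F)F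
Why: A silyl triflate with 2,6-lutidine silylates both the primary and the hindered axial secondary hydroxyl at low temperature without enolising the ketone.

Step 19
Reactants: 23 silylated ketone
Product: 24 C7=C8 enol triflate (C8–OSO2CF3)
Conditions: KN(SiMe3)2, PhNTf2, THF, −78 °C
Reagents that add atoms: N-phenylbis(trifluoromethanesulfonimide), FC(F)(F)S(=O)(=O)N(c1ccccc1)S(=O)(=O)C(F)(F)F
Why: Kinetic deprotonation with a bulky amide base removes a C7 methylene proton rather than the C9 methine proton, which is shielded by quaternary C10 and the axial C1 silyloxy group, and O-triflation of the enolate gives the C7=C8 enol triflate regioselectively.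

Step 20
Reactants: 24 enol triflate
Product: 25 methyl ester at C8 (C12), C7=C8 alkene, O1 and O11 as triethylsilyl ethers
Conditions: Pd(OAc)2 (5 mol%), PPh3, CO (1 atm), MeOH, Et3N, DMF, 50 °C
Reagents that add atoms: carbon monoxide, [C-]#[O+]; methanol, CO
Why: Palladium-catalysed methoxycarbonylation of an enol triflate (oxidative addition to zerovalent palladium, CO insertion, methanolysis of the acylpalladium species) installs C12 as the conjugated methyl ester with the alkene fixed at C7=C8.

Step 21
Reactants: 25 silylated enoate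
Product: 26 diol enoate (1α-OH, 9β-CH2OH)
Conditions: HF·pyridine, pyridine, THF, 0 °C → rt
Reagents that add atoms: none
Why: Fluoride cleavage of the two triethylsilyl ethers under buffered conditions frees O1 and O11 before the acid-sensitive tertiary allylic alcohol is introduced.

Step 22
Reactants: 26 diol enoate; 27 2-methylbut-3-en-2-ol
Product: 28 triol with the complete (E)-4-hydroxy-4-methylpent-2-enyl side chain on C4
Conditions: 27 (excess), second-generation Grubbs catalyst (5 mol%), CH2Cl2, 40 °C
Reagents that add atoms: none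
Why: Cross-metathesis of a monosubstituted alkene with a tertiary allylic alcohol is known to give the (E)-disubstituted alkene selectively, and the trisubstituted, ester-conjugated C7=C8 alkene does not take part.

Step 23
Reactants: 28 triol
Product: 29 CNP0167913.1, methyl (1R,4aR,5S,6S,8S,8aS)-6-chloro-1-formyl-8-hydroxy-5-[(2E)-4-hydroxy-4-methylpent-2-en-1-yl]-5,8a-dimethyl-1,4,4a,5,6,7,8,8a-octahydronaphthalene-2-carboxylate
Conditions: TEMPO (10 mol%), PhI(OAc)2, CH2Cl2, rt
Reagents that add atoms: none
Why: TEMPO/PhI(OAc)2 oxidises the primary C11 alcohol to the aldehyde in preference to the hindered axial C1 alcohol and the tertiary alcohol, under conditions mild enough to leave C9 unepimerised and the alkene in place.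

**Compound list**

1 | pent-4-en-1-ol | C=CCCCO | starting material
2 | tert-butyldimethyl(pent-4-en-1-yloxy)silane | C=CCCCO[Si](C)(C)C(C)(C)C | intermediate
3 | methacrolein (2-methylprop-2-enal) | CC(=C)C=O | starting material
4 | (2E)-6-[(tert-butyldimethylsilyl)oxy]-2-methylhex-2-enal | CC(C)(C)[Si](C)(C)OCCC/C=C(\C)C=O | intermediate
5 | (4S,5E)-9-[(tert-butyldimethylsilyl)oxy]-5-methylnona-1,5-dien-4-ol | CC(C)(C)[Si](C)(C)OCCC/C=C(\C)[C@@H](O)CC=C | intermediate
6 | (4S,5E)-4,9-bis[(tert-butyldimethylsilyl)oxy]-5-methylnona-1,5-diene | CC(C)(C)[Si](C)(C)OCCC/C=C(\C)[C@@H](O[Si](C)(C)C(C)(C)C)CC=C | intermediate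
7 | (2E,5S,6E)-5,10-bis[(tert-butyldimethylsilyl)oxy]-2,6-dimethyldeca-2,6-dienal | CC(C)(C)[Si](C)(C)OCCC/C=C(\C)[C@@H](O[Si](C)(C)C(C)(C)C)C/C=C(\C)C=O | intermediate
8 | (2E,5S,6E)-5,10-bis[(tert-butyldimethylsilyl)oxy]-2,6-dimethyldeca-2,6-dien-1-ol | CC(C)(C)[Si](C)(C)OCCC/C=C(\C)[C@@H](O[Si](C)(C)C(C)(C)C)C/C=C(\C)CO | intermediate
9 | {(2R,3R)-3-[(2S,3E)-2,7-bis[(tert-butyldimethylsilyl)oxy]-3-methylhept-3-en-1-yl]-2-methyloxiran-2-yl}methanol | CC(C)(C)[Si](C)(C)OCCC/C=C(\C)[C@@H](O[Si](C)(C)C(C)(C)C)C[C@H]1O[C@]1(C)CO | intermediate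
10 | (2R,3S,5S,6E)-5,10-bis[(tert-butyldimethylsilyl)oxy]-3-chloro-2,6-dimethyldec-6-ene-1,2-diol | CC(C)(C)[Si](C)(C)OCCC/C=C(\C)[C@@H](O[Si](C)(C)C(C)(C)C)C[C@H](Cl)[C@](C)(O)CO | intermediate
11 | (2R,3S,5S,6E)-5,10-bis[(tert-butyldimethylsilyl)oxy]-3-chloro-2-hydroxy-2,6-dimethyldec-6-en-1-yl 4-methylbenzenesulfonate | CC(C)(C)[Si](C)(C)OCCC/C=C(\C)[C@@H](O[Si](C)(C)C(C)(C)C)C[C@H](Cl)[C@](C)(O)COS(=O)(=O)c1ccc(C)cc1 | intermediate
12 | (2R)-2-[(1S,3S,4E)-3,8-bis[(tert-butyldimethylsilyl)oxy]-1-chloro-4-methyloct-4-en-1-yl]-2-methyloxirane | CC(C)(C)[Si](C)(C)OCCC/C=C(\C)[C@@H](O[Si](C)(C)C(C)(C)C)C[C@H](Cl)[C@@]1(C)CO1 | intermediate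
13 | (4R,5S,7S,8E)-7,12-bis[(tert-butyldimethylsilyl)oxy]-5-chloro-4,8-dimethyldodeca-1,8-dien-4-ol | CC(C)(C)[Si](C)(C)OCCC/C=C(\C)[C@@H](O[Si](C)(C)C(C)(C)C)C[C@H](Cl)[C@](C)(O)CC=C | intermediate
14 | (4E,6S,8S,9R)-8-chloro-5,9-dimethyldodeca-4,11-diene-1,6,9-triol | OCCC/C=C(\C)[C@@H](O)C[C@H](Cl)[C@](C)(O)CC=C | intermediate
15 | (4E,6S,8S,9R)-8-chloro-6,9-dihydroxy-5,9-dimethyldodeca-4,11-dienal | O=CCC/C=C(\C)[C@@H](O)C[C@H](Cl)[C@](C)(O)CC=C | intermediate
16 | (4E,6S,8S,9R)-8-chloro-9-hydroxy-5,9-dimethyl-1-oxododeca-4,11-dien-6-yl acetate | O=CCC/C=C(\C)[C@@H](OC(C)=O)C[C@H](Cl)[C@](C)(O)CC=C | intermediate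
17 | methyl (6E,8S,10S,11R)-8-(acetyloxy)-10-chloro-11-hydroxy-7,11-dimethyl-3-oxotetradeca-6,13-dienoate | COC(=O)CC(=O)CC/C=C(\C)[C@@H](OC(C)=O)C[C@H](Cl)[C@](C)(O)CC=C | intermediate
18 | C3/C4-bridged chloronium ion from 17 (C3 S, C4 S; chlorine anti to the departed hydroxyl) | COC(=O)CC(=O)CC/C=C(\C)[C@@H](OC(C)=O)C[C@@H]1[Cl+][C@@]1(C)CC=C | intermediate
19 | methyl (1R,4aR,5S,6S,8S,8aS)-8-(acetyloxy)-6-chloro-5,8a-dimethyl-2-oxo-5-(prop-2-en-1-yl)decahydronaphthalene-1-carboxylate (C8 ketone, 9β-ester, 1α-OAc, 3β-Cl, 4α-allyl) | O=C1CC[C@H]2[C@](C)(CC=C)[C@@H](Cl)C[C@H](OC(C)=O)[C@]2(C)[C@H]1C(=O)OC | intermediate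
20 | C8 ethylene ketal (1,3-dioxolane) of 19 | O1CCOC12CC[C@H]3[C@](C)(CC=C)[C@@H](Cl)C[C@H](OC(C)=O)[C@]3(C)[C@H]2C(=O)OC | intermediate
21 | C8 ethylene ketal, 1α-hydroxy, 9β-hydroxymethyl diol | O1CCOC12CC[C@H]3[C@](C)(CC=C)[C@@H](Cl)C[C@H](O)[C@]3(C)[C@H]2CO | intermediate
22 | keto diol: 1α-hydroxy-9β-(hydroxymethyl)-3β-chloro-4β,10β-dimethyl-4α-(prop-2-enyl)-5α-H-decalin-8-one | O=C1CC[C@H]2[C@](C)(CC=C)[C@@H](Cl)C[C@H](O)[C@]2(C)[C@H]1CO | intermediate
23 | bis(triethylsilyl) ether of 22 | O=C1CC[C@H]2[C@](C)(CC=C)[C@@H](Cl)C[C@H](O[Si](CC)(CC)CC)[C@]2(C)[C@H]1CO[Si](CC)(CC)CC | intermediate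
24 | C7=C8 enol trifluoromethanesulfonate of 23 | FC(F)(F)S(=O)(=O)OC1=CC[C@H]2[C@](C)(CC=C)[C@@H](Cl)C[C@H](O[Si](CC)(CC)CC)[C@]2(C)[C@H]1CO[Si](CC)(CC)CC | intermediate
25 | methyl C7=C8 enoate (C12 ester on C8), O1 and O11 triethylsilyl ethers | COC(=O)C1=CC[C@H]2[C@](C)(CC=C)[C@@H](Cl)C[C@H](O[Si](CC)(CC)CC)[C@]2(C)[C@H]1CO[Si](CC)(CC)CC | intermediate
26 | methyl enoate diol (1α-OH, 9β-CH2OH, 4α-allyl) | COC(=O)C1=CC[C@H]2[C@](C)(CC=C)[C@@H](Cl)C[C@H](O)[C@]2(C)[C@H]1CO | intermediate
27 | 2-methylbut-3-en-2-ol | CC(C)(O)C=C | starting material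
28 | methyl enoate triol with (E)-4-hydroxy-4-methylpent-2-enyl on C4 | COC(=O)C1=CC[C@H]2[C@](C)(C/C=C/C(C)(C)O)[C@@H](Cl)C[C@H](O)[C@]2(C)[C@H]1CO | intermediate
29 | CNP0167913.1, methyl (1R,4aR,5S,6S,8S,8aS)-6-chloro-1-formyl-8-hydroxy-5-[(2E)-4-hydroxy-4-methylpent-2-en-1-yl]-5,8a-dimethyl-1,4,4a,5,6,7,8,8a-octahydronaphthalene-2-carboxylate | COC(=O)C1=CC[C@H]2[C@](C)(C/C=C/C(C)(C)O)[C@@H](Cl)C[C@H](O)[C@]2(C)[C@H]1C=O | target

**Step count and risks**

Total steps: 23. Longest linear sequence: 23 steps (1 → 29); the route is fully linear.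

Steps most likely to fail:

1. Step 15 (bears the label). What may go wrong: the chloronium ion may open to a free C4 cation before ring A closes, which would scramble C4; the neighbouring acetate carbonyl may capture the C10 cation ahead of C9; or the allylic acetate may ionise. The fallback uses the known chloronium-induced polyene cyclization of an alkene and sets out from allylic alcohol 8. Mesylation and LiBr should give the allylic bromide F1. Stille coupling with CH2=CHSnBu3 and Pd(PPh3)4 should join vinyl at the primary carbon and give the skipped triene F2 with the (E)-C3=C4 alkene. HF·pyridine should then give the diol F3, TEMPO/PhI(OAc)2 the hydroxy aldehyde F4, Ac2O/pyridine the acetoxy aldehyde F5, and SnCl2-catalysed reaction with methyl diazoacetate the triene β-keto ester F6. Et2SCl·SbCl6 in MeNO2 at low temperature should deliver Cl+ to the most electron-rich C3=C4 alkene and trigger the same chair–chair bicyclization. Both chloronium faces form; only the one matched with an axial O1 leads on to 19, and the diastereomeric material is removed by chromatography. The route is rejoined at 19.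

2. Step 12. What may go wrong: concurrent oxidation of the allylic C1 hydroxyl. The fallback replaces chemoselective oxidation by protecting-group differentiation and sets out from 13. HF·pyridine/pyridine at 0 °C should cleave only the primary silyl ether and give the mono-silylated diol F7. Dess–Martin oxidation should give the silyloxy aldehyde F8. Full desilylation with HF·pyridine at rt then returns to the route at 15.

3. Step 19. What may go wrong: enolisation toward C9 followed by β-elimination of the C11 silyloxy group, or triflation on the wrong side of the ketone. The fallback is a Shapiro route and sets out from 23. Condensation with 2,4,6-iPr3C6H2SO2NHNH2 should give the arylsulfonyl hydrazone F9. n-BuLi in THF/TMEDA should deprotonate the C7 methylene syn to the N–N bond and expel N2 and sulfinate to give the C8 vinyllithium. Trapping with ClCO2Me gives the methyl ester directly and rejoins the route at 25.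

**Further compounds**

F1 | step 15 | (2E,5S,6E)-1-bromo-5,10-bis[(tert-butyldimethylsilyl)oxy]-2,6-dimethyldeca-2,6-diene | CC(C)(C)[Si](C)(C)OCCC/C=C(\C)[C@@H](O[Si](C)(C)C(C)(C)C)C/C=C(\C)CBr
F2 | step 15 | (4E,7S,8E)-7,12-bis[(tert-butyldimethylsilyl)oxy]-4,8-dimethyldodeca-1,4,8-triene | CC(C)(C)[Si](C)(C)OCCC/C=C(\C)[C@@H](O[Si](C)(C)C(C)(C)C)C/C=C(\C)CC=C
F3 | step 15 | (4E,6S,8E)-5,9-dimethyldodeca-4,8,11-triene-1,6-diol | OCCC/C=C(\C)[C@@H](O)C/C=C(\C)CC=C
F4 | step 15 | (4E,6S,8E)-6-hydroxy-5,9-dimethyldodeca-4,8,11-trienal | O=CCC/C=C(\C)[C@@H](O)C/C=C(\C)CC=C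
F5 | step 15 | (4E,6S,8E)-5,9-dimethyl-1-oxododeca-4,8,11-trien-6-yl acetate | O=CCC/C=C(\C)[C@@H](OC(C)=O)C/C=C(\C)CC=C
F6 | step 15 | methyl (6E,8S,10E)-8-(acetyloxy)-7,11-dimethyl-3-oxotetradeca-6,10,13-trienoate | COC(=O)CC(=O)CC/C=C(\C)[C@@H](OC(C)=O)C/C=C(\C)CC=C
F7 | step 12 | (4E,6S,8S,9R)-6-[(tert-butyldimethylsilyl)oxy]-8-chloro-5,9-dimethyldodeca-4,11-diene-1,9-diol | OCCC/C=C(\C)[C@@H](O[Si](C)(C)C(C)(C)C)C[C@H](Cl)[C@](C)(O)CC=C
F8 | step 12 | (4E,6S,8S,9R)-6-[(tert-butyldimethylsilyl)oxy]-8-chloro-9-hydroxy-5,9-dimethyldodeca-4,11-dienal | O=CCC/C=C(\C)[C@@H](O[Si](C)(C)C(C)(C)C)C[C@H](Cl)[C@](C)(O)CC=C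
F9 | step 19 | 2,4,6-triisopropylbenzenesulfonyl hydrazone of ketone 23 (N–N syn to C7) | CC(C)c1cc(C(C)C)c(c(c1)C(C)C)S(=O)(=O)N/N=C1\CC[C@H]2[C@](C)(CC=C)[C@@H](Cl)C[C@H](O[Si](CC)(CC)CC)[C@]2(C)[C@H]1CO[Si](CC)(CC)CC
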